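**Plan**
- Retrosynthesis: the side chain is cut at C12–C13 (B‑alkyl Suzuki–Miyaura coupling with chloroprene) and C11–C12 (Wittig), leaving a C11 aldehyde on the decalin. Ring B is then cut at C7–C8 and C9–C10 ([4+2]), and ring A at C5–C10 (aldol condensation) and at the malonate carbon C4 (alkylation).
- Enabling feature: in ring B the C6 oxygen and the C8 methyl are 1,3‑related and C9 carries a one‑carbon branch. C7=C6(OSi)–C5=C10 on ring A is therefore a 2‑silyloxydiene and C8–C9 with C17 and C11 is but‑2‑ynal; a gem‑diester at C4 keeps the diene achiral.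
- Forward order: ring A by enamine aldol condensation, ring B by the asymmetric Diels–Alder reaction, then C8/C9, the C4 groups, C6, and last the diene side chain.
- Stereochemistry: C10 from the chiral boron catalyst; C8 by epoxidation anti to the C10 methyl; C9 by protonation anti to the C8 and C10 methyls; C5 by axial protonation (trans fusion); C6 by dissolving‑metal reduction to the equatorial alcohol; C4 by silylating the equatorial CH2OH and reducing the axial one to CH3.

Key step: step 9

Remark on numbering: bicyclic compounds carry labdane numbering (ring A C1–C5, C10; ring B C5–C10; C11 on C9; C17 = methyl on C8; C18/C19 = equatorial/axial carbon on C4; C20 = methyl on C10); "syn" and "anti" refer to the face of C20. The target is (4S,5S,6R,8S,9S,10R).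
Assumption: the sense of induction of the oxazaborolidinium catalyst with this diene is not known; the (S)‑catalyst is written, and its mirror image would be used if it gave the (10S)‑adduct.

Step 1
Reactants: 1 dimethyl 2-allylmalonate; 2 2-(3-chloropropyl)-2-methyl-1,3-dioxolane
Product: 3 dimethyl 2-allyl-2-[3-(2-methyl-1,3-dioxolan-2-yl)propyl]malonate
Conditions: NaH, DMF, 0 °C; then 2, NaI (cat.), 70 °C
Reagents that add atoms: none
Why: Malonate alkylation (SN2) of the sodium enolate by the primary chloride, activated in situ as the iodide (Finkelstein), with the ketone masked as its dioxolane so that it can neither enolise nor close to a cyclopropyl ketone.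

Step 2
Reactants: 3 dimethyl 2-allyl-2-[3-(2-methyl-1,3-dioxolan-2-yl)propyl]malonate
Product: 5 dimethyl 2-[3-(2-methyl-1,3-dioxolan-2-yl)propyl]-2-(2-oxoethyl)malonate, via ozonide 4 (not isolated)
Conditions: O3, CH2Cl2, −78 °C; then PPh3, −78 °C → rt
Reagents that add atoms: ozone, [O-][O+]=O
Why: Ozonolysis of the only alkene with reductive work-up should give the aldehyde, the ketal and the esters being inert to ozone.

Step 3
Reactants: 5 dimethyl 2-[3-(2-methyl-1,3-dioxolan-2-yl)propyl]-2-(2-oxoethyl)malonate
Product: 6 dimethyl 2-(2-oxoethyl)-2-(4-oxopentyl)malonate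
Conditions: 1 M aq. HCl, THF, rt
Reagents that add atoms: water, O
Why: Acid-catalysed ketal hydrolysis should free the methyl ketone while the esters and the aldehyde survive dilute acid at room temperature.

Step 4
Reactants: 6 dimethyl 2-(2-oxoethyl)-2-(4-oxopentyl)malonate
Product: 8 dimethyl 2-formyl-3-methylcyclohex-2-ene-1,1-dicarboxylate, via aldol 7 (not isolated)
Conditions: piperidine (0.3 equiv), AcOH (0.3 equiv), toluene, 4 Å MS, 80 °C
Reagents that add atoms: none
Why: Amine-catalysed intramolecular aldol condensation, in which piperidine turns the aldehyde rather than the ketone into an enamine whose α-carbon (C5) attacks the methyl ketone (C10) in a 6-enolexo closure of ring A helped by the quaternary malonate carbon, and dehydration gives the tetrasubstituted enal.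

Step 5
Reactants: 8 dimethyl 2-formyl-3-methylcyclohex-2-ene-1,1-dicarboxylate
Product: 9 dimethyl 2-ethynyl-3-methylcyclohex-2-ene-1,1-dicarboxylate
Conditions: dimethyl (1-diazo-2-oxopropyl)phosphonate, K2CO3, MeOH, 0 °C → rt
Reagents that add atoms: dimethyl (1-diazo-2-oxopropyl)phosphonate, CC(=O)C(=[N+]=[N-])P(=O)(OC)OC
Why: Ohira–Bestmann alkynylation of the non-enolisable enal adds the missing carbon (C7) without passing through a secondary alkoxide, which after methyl Grignard addition would lactonise onto the neighbouring esters.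

Step 6
Reactants: 9 dimethyl 2-ethynyl-3-methylcyclohex-2-ene-1,1-dicarboxylate
Product: 10 dimethyl 2-acetyl-3-methylcyclohex-2-ene-1,1-dicarboxylate
Conditions: Ph3PAuNTf2 (2 mol %), 1,4-dioxane/H2O, 60 °C
Reagents that add atoms: water, O
Why: Gold-catalysed Markovnikov hydration of the terminal alkyne should give the methyl ketone, and participation of a neighbouring ester carbonyl at the gold-activated alkyne leads to the same regiochemistry.

Step 7
Reactants: 10 dimethyl 2-acetyl-3-methylcyclohex-2-ene-1,1-dicarboxylate
Product: 11 dimethyl 3-methyl-2-[1-(triisopropylsilyloxy)vinyl]cyclohex-2-ene-1,1-dicarboxylate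
Conditions: TIPSOTf, Et3N, CH2Cl2, 0 °C
Reagents that add atoms: triisopropylsilyl trifluoromethanesulfonate, CC(C)[Si](OS(=O)(=O)C(F)(F)F)(C(C)C)C(C)C
Why: Soft enolisation (O-silylation, then deprotonation of the acetyl methyl by Et3N) should give the cross-conjugated 2-silyloxydiene, because the acetyl group is twisted out of conjugation and the γ-hydrogens are not activated.

Step 8
Reactants: 12 but-2-yn-1-ol
Product: 13 but-2-ynal
Conditions: MnO2, CH2Cl2, rt; filtered and used as a dried solution
Reagents that add atoms: none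
Why: MnO2 oxidation of a propargylic alcohol stops at the aldehyde, and the volatile ynal is not isolated neat.

Step 9
Reactants: 11 dimethyl 3-methyl-2-[1-(triisopropylsilyloxy)vinyl]cyclohex-2-ene-1,1-dicarboxylate; 13 but-2-ynal
Product: 14 dimethyl (4aR)-5-formyl-4a,6-dimethyl-8-(triisopropylsilyloxy)-3,4,4a,7-tetrahydronaphthalene-1,1(2H)-dicarboxylate
Conditions: (S)-3,3-diphenyl-1-(o-tolyl)tetrahydro-1H,3H-pyrrolo[1,2-c][1,3,2]oxazaborole (20 mol %), Tf2NH (17 mol %), CH2Cl2, −78 → −40 °C
Reagents that add atoms: none
Why: Proposed new method: the ynal binds through its carbonyl oxygen to the cationic boron centre, which lowers the alkyne LUMO, and the diene adds in a concerted, asynchronous [4+2] cycloaddition in which the nucleophilic terminus C7 bonds ahead to the β-carbon C8 while C10 bonds to the α-carbon C9. The closest known reactions are thermal Diels–Alder additions of 2-methyl-1-vinylcyclohexene-type dienes to acetylenic dienophiles, oxazaborolidinium-catalysed additions of 2-silyloxydienes to enals, and chiral boron Lewis acid catalysed additions of acetylenic aldehydes to simple dienes; enantiofacial control at a fully substituted diene terminus by an alkyne-bound catalyst is the untested part. Ring B is closed by intermolecular suprafacial [4+2] annulation onto ring A and emerges as a cyclohexa-1,4-diene, so C5 stays sp2 and C10 is the only new stereocentre. C10 is controlled by the catalyst alone, since the gem-diester makes the two diene faces enantiotopic and the aryl groups around the coordinated formyl group should leave only one approach open. The step needs para regiochemistry, secured by the large HOMO coefficient at C7 and by the unhindered CH2 terminus meeting the methyl-bearing alkyne carbon, and [4+2] periselectivity over Mukaiyama aldol addition to the formyl group, which the bulky acid-stable TIPS group and low temperature should favour.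

Step 10
Reactants: 14 dimethyl (4aR)-5-formyl-4a,6-dimethyl-8-(triisopropylsilyloxy)-3,4,4a,7-tetrahydronaphthalene-1,1(2H)-dicarboxylate
Product: 15 8,9-epoxy aldehyde (epoxide oxygen anti to C20)
Conditions: 30% aq. H2O2, NaOH (cat.), MeOH, 0 °C
Reagents that add atoms: hydrogen peroxide, OO
Why: Weitz–Scheffer nucleophilic epoxidation, in which hydroperoxide adds to the β-carbon C8 of the enal from the face anti to the quasi-axial C10 methyl and the enolate closes onto oxygen on that face, while the silyl enol ether and the esters are not attacked by the nucleophilic oxidant.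

Step 11
Reactants: 15 8,9-epoxy aldehyde (epoxide oxygen anti to C20)
Product: 16 8-hydroxy-9-formyl aldol (8-OH and H-9 anti to C20)
Conditions: SmI2 (2.2 equiv), THF/MeOH, −90 °C
Reagents that add atoms: none
Why: Reductive opening of an α,β-epoxy carbonyl compound by divalent samarium, in which the ketyl fragments at the Cα–O bond, the samarium enolate is protonated at C9 from the face anti to the C8 and C10 methyls (formyl equatorial, also the more stable position), and the C8 oxygen keeps the configuration set in step 10.

Step 12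
Reactants: 16 8-hydroxy-9-formyl aldol (8-OH and H-9 anti to C20)
Product: 17 8-O-triethylsilyl aldol
Conditions: TESOTf, 2,6-lutidine, CH2Cl2, −78 → −40 °C
Reagents that add atoms: triethylsilyl trifluoromethanesulfonate, CC[Si](CC)(CC)OS(=O)(=O)C(F)(F)F
Why: Silylation of the hindered tertiary alcohol with a silyl triflate masks the β-hydroxyl, which blocks retro-aldol cleavage in the basic olefination that follows.

Step 13
Reactants: 17 8-O-triethylsilyl aldol
Product: 18 9-vinyl compound (C11=C12)
Conditions: Ph3PCH3Br, KHMDS, THF, 0 °C; then 17, −78 → 0 °C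
Reagents that add atoms: methyltriphenylphosphonium bromide, C[P+](c1ccccc1)(c1ccccc1)c1ccccc1.[Br-]
Why: Wittig methylenation with the unstabilised ylide should add to the hindered aldehyde faster than it enolises C9, and the esters and both silyl groups are inert.

Step 14
Reactants: 18 9-vinyl compound (C11=C12)
Product: 19 18,19-diol (enol ether and TES ether retained)
Conditions: LiAlH4, THF, 0 → 40 °C; Rochelle-salt work-up
Reagents that add atoms: none
Why: LiAlH4 reduces both neopentyl methyl esters to the 1,3-diol while the silyl enol ether, the TES ether and the isolated alkene are untouched.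

Step 15
Reactants: 19 18,19-diol (enol ether and TES ether retained)
Product: 20 trans-fused 6-ketone with free 8-OH and 18,19-diol
Conditions: 48% aq. HF, MeCN, 0 °C → rt
Reagents that add atoms: none
Why: Hydrolysis of the silyl enol ether with axial protonation at C5 on the face anti to the C10 methyl should give the trans-fused ketone (also the thermodynamic fusion), and the tertiary TES ether is cleaved in the same operation; any internal hemiketal is in equilibrium with this ketone.

Step 16
Reactants: 20 trans-fused 6-ketone with free 8-OH and 18,19-diol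
Product: 21 6,8,18,19-tetraol (6-OH equatorial and anti to C20)
Conditions: Li, NH3(l)/THF, −78 → −33 °C (ketone added to the metal solution); then NH4Cl
Reagents that add atoms: none
Why: Dissolving-metal reduction protonates the ketyl-derived carbanion to the more stable equatorial alkoxide, whereas hydride reagents would attack the open face and give the axial alcohol; the isolated alkene and the alcohols are inert.

Step 17
Reactants: 21 6,8,18,19-tetraol (6-OH equatorial and anti to C20)
Product: 22 18-O-TBS ether (equatorial CH2OTBS and axial CH2OH on C4)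
Conditions: TBSCl (1.0 equiv), imidazole, DMF, −30 → 0 °C
Reagents that add atoms: tert-butyldimethylsilyl chloride, CC(C)(C)[Si](C)(C)Cl
Why: Steric differentiation of the diastereotopic hydroxymethyl groups by selective silylation, the equatorial one on the periphery reacting first and the axial one being shielded by the syn-axial C10 methyl, which sets C4; the secondary and tertiary hydroxyls do not react at low temperature.

Step 18
Reactants: 22 18-O-TBS ether (equatorial CH2OTBS and axial CH2OH on C4)
Product: 23 19-mesylate
Conditions: MsCl (1.1 equiv), Et3N, CH2Cl2, −30 °C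
Reagents that add atoms: methanesulfonyl chloride, CS(=O)(=O)Cl
Why: Sulfonylation is fastest at the one remaining primary hydroxyl, the peri-shielded secondary and the tertiary alcohol staying free.

Step 19
Reactants: 23 19-mesylate
Product: 24 C19-methyl 6,8-diol
Conditions: LiEt3BH (excess), THF, 0 → 60 °C
Reagents that add atoms: none
Why: SN2 hydride displacement of a neopentyl mesylate by LiEt3BH is the standard way to turn an axial C4 hydroxymethyl into methyl, and the equatorial C6 alkoxide cannot reach C19.

Step 20
Reactants: 24 C19-methyl 6,8-diol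
Product: 25 6-acetate
Conditions: Ac2O, pyridine, DMAP (cat.), CH2Cl2, rt
Reagents that add atoms: acetic anhydride, CC(=O)OC(C)=O
Why: DMAP-catalysed acylation takes the only reactive (secondary) hydroxyl, since the tertiary C8 alcohol is not acetylated under these conditions.

Step 21
Reactants: 25 6-acetate; 26 chloroprene (2-chlorobuta-1,3-diene)
Product: 28 18-O-TBS ether of the target, via alkylborane 27 (not isolated)
Conditions: 9-BBN, THF, rt → 50 °C; then 3 M aq. K3PO4, 26, Pd(OAc)2 (5 mol %), SPhos (10 mol %), 45 °C, sealed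
Reagents that add atoms: none
Why: Anti-Markovnikov hydroboration of the terminal alkene followed by B-alkyl Suzuki–Miyaura coupling with the alkenyl chloride installs the 2-substituted buta-1,3-diene in one operation, and the acetate, silyl ether and tertiary alcohol tolerate the mildly basic conditions.

Step 22
Reactants: 28 18-O-TBS ether of the target
Product: 29 target, (4S,5S,6R,8S,9S,10R)-8,18-dihydroxylabda-13(16),14-dien-6-yl acetate
Conditions: HF·pyridine, pyridine/THF, 0 °C → rt
Reagents that add atoms: none
Why: Fluoride cleavage of the primary silyl ether under buffered, slightly acidic conditions should avoid acetyl migration from O6 to the neighbouring primary alcohol and spare the diene and the tertiary alcohol.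

**Compound list**
1 | dimethyl 2-allylmalonate | C=CCC(C(=O)OC)C(=O)OC | starting material
2 | 2-(3-chloropropyl)-2-methyl-1,3-dioxolane | CC1(CCCCl)OCCO1 | starting material
3 | dimethyl 2-allyl-2-[3-(2-methyl-1,3-dioxolan-2-yl)propyl]malonate | C=CCC(CCCC1(C)OCCO1)(C(=O)OC)C(=O)OC | intermediate
4 | ozonide (1,2,4-trioxolane) of 3 | O1OC(CC(CCCC2(C)OCCO2)(C(=O)OC)C(=O)OC)OC1 | intermediate
5 | dimethyl 2-[3-(2-methyl-1,3-dioxolan-2-yl)propyl]-2-(2-oxoethyl)malonate | O=CCC(CCCC1(C)OCCO1)(C(=O)OC)C(=O)OC | intermediate
6 | dimethyl 2-(2-oxoethyl)-2-(4-oxopentyl)malonate | CC(=O)CCCC(CC=O)(C(=O)OC)C(=O)OC | intermediate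
7 | dimethyl 2-formyl-3-hydroxy-3-methylcyclohexane-1,1-dicarboxylate (aldol, racemic) | O=CC1C(C)(O)CCCC1(C(=O)OC)C(=O)OC | intermediate
8 | dimethyl 2-formyl-3-methylcyclohex-2-ene-1,1-dicarboxylate | O=CC1=C(C)CCCC1(C(=O)OC)C(=O)OC | intermediate
9 | dimethyl 2-ethynyl-3-methylcyclohex-2-ene-1,1-dicarboxylate | C#CC1=C(C)CCCC1(C(=O)OC)C(=O)OC | intermediate
10 | dimethyl 2-acetyl-3-methylcyclohex-2-ene-1,1-dicarboxylate | CC(=O)C1=C(C)CCCC1(C(=O)OC)C(=O)OC | intermediate
11 | dimethyl 3-methyl-2-[1-(triisopropylsilyloxy)vinyl]cyclohex-2-ene-1,1-dicarboxylate (ring A 2-silyloxydiene) | C=C(O[Si](C(C)C)(C(C)C)C(C)C)C1=C(C)CCCC1(C(=O)OC)C(=O)OC | intermediate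
12 | but-2-yn-1-ol | CC#CCO | starting material
13 | but-2-ynal | CC#CC=O | intermediate
14 | dimethyl (4aR)-5-formyl-4a,6-dimethyl-8-(triisopropylsilyloxy)-3,4,4a,7-tetrahydronaphthalene-1,1(2H)-dicarboxylate; labdane numbering: (10R), C5=C6(OTIPS), C8=C9–CHO | O=CC1=C(C)CC(O[Si](C(C)C)(C(C)C)C(C)C)=C2C(C(=O)OC)(C(=O)OC)CCC[C@@]12C | intermediate
15 | 8,9-epoxide of 14, oxygen anti to C20 | O=C[C@]31[C@]2(C)CCCC(C(=O)OC)(C(=O)OC)C2=C(O[Si](C(C)C)(C(C)C)C(C)C)C[C@]1(C)O3 | intermediate
16 | aldol: 9-CHO (syn to C20, H-9 anti), 8-OH anti to C20 and C17 syn, C5=C6(OTIPS), 4,4-diester | O=C[C@H]1[C@]2(C)CCCC(C(=O)OC)(C(=O)OC)C2=C(O[Si](C(C)C)(C(C)C)C(C)C)C[C@]1(C)O | intermediate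
17 | 8-O-TES ether of 16 | O=C[C@H]1[C@]2(C)CCCC(C(=O)OC)(C(=O)OC)C2=C(O[Si](C(C)C)(C(C)C)C(C)C)C[C@]1(C)O[Si](CC)(CC)CC | intermediate
18 | 9-vinyl compound (CHO of 17 replaced by CH=CH2) | C=C[C@H]1[C@]2(C)CCCC(C(=O)OC)(C(=O)OC)C2=C(O[Si](C(C)C)(C(C)C)C(C)C)C[C@]1(C)O[Si](CC)(CC)CC | intermediate
19 | 4,4-bis(hydroxymethyl) compound (both esters of 18 reduced) | C=C[C@H]1[C@]2(C)CCCC(CO)(CO)C2=C(O[Si](C(C)C)(C(C)C)C(C)C)C[C@]1(C)O[Si](CC)(CC)CC | intermediate
20 | trans-decalin 6-ketone: H-5 anti to C20, 8-OH free, 4,4-bis(hydroxymethyl), 9-vinyl | C=C[C@H]1[C@]2(C)CCCC(CO)(CO)[C@H]2C(=O)C[C@]1(C)O | intermediate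
21 | tetraol: 6-OH equatorial (anti to C20), 8-OH, 4,4-bis(hydroxymethyl), 9-vinyl | C=C[C@H]1[C@]2(C)CCCC(CO)(CO)[C@H]2[C@H](O)C[C@]1(C)O | intermediate
22 | 18-O-TBS ether: equatorial CH2OTBS (anti to C20), axial CH2OH (syn to C20) | C=C[C@H]1[C@]2(C)CCC[C@](CO)(CO[Si](C)(C)C(C)(C)C)[C@H]2[C@H](O)C[C@]1(C)O | intermediate
23 | 19-mesylate of 22 | C=C[C@H]1[C@]2(C)CCC[C@](COS(C)(=O)=O)(CO[Si](C)(C)C(C)(C)C)[C@H]2[C@H](O)C[C@]1(C)O | intermediate
24 | C19-methyl compound: axial CH3 on C4, 6-OH and 8-OH free, 18-OTBS, 9-vinyl | C=C[C@H]1[C@]2(C)CCC[C@](C)(CO[Si](C)(C)C(C)(C)C)[C@H]2[C@H](O)C[C@]1(C)O | intermediate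
25 | 6-acetate of 24 | C=C[C@H]1[C@]2(C)CCC[C@](C)(CO[Si](C)(C)C(C)(C)C)[C@H]2[C@H](OC(C)=O)C[C@]1(C)O | intermediate
26 | chloroprene (2-chlorobuta-1,3-diene) | C=CC(Cl)=C | starting material
27 | B-alkyl-9-BBN from 25 (boron on C12) | C(C[C@H]1[C@]2(C)CCC[C@](C)(CO[Si](C)(C)C(C)(C)C)[C@H]2[C@H](OC(C)=O)C[C@]1(C)O)B3C4CCCC3CCC4 | intermediate
28 | 18-O-TBS ether of the target | C=CC(=C)CC[C@H]1[C@]2(C)CCC[C@](C)(CO[Si](C)(C)C(C)(C)C)[C@H]2[C@H](OC(C)=O)C[C@]1(C)O | intermediate
29 | (4S,5S,6R,8S,9S,10R)-8,18-dihydroxylabda-13(16),14-dien-6-yl acetate | C=CC(=C)CC[C@H]1[C@]2(C)CCC[C@](C)(CO)[C@H]2[C@H](OC(C)=O)C[C@]1(C)O | target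

**Step count**
Total: 22 steps. Longest linear sequence: 21 steps (steps 1–7 and 9–22; step 8 is a one-step side branch).

**Three steps most likely to fail**

Step 9 (proposed method). The catalyst may not discriminate the faces of the hindered diene well enough, or the reaction may divert to Mukaiyama aldol or Michael addition at the Lewis-acid-bound aldehyde. The fallback sets out from 11 and 13 and returns at 14. The cycloaddition is run without chiral control, thermally in toluene at 110 °C or with Me2AlCl at −40 °C, as is known for 2-methyl-1-vinylcyclohexene-type dienes with acetylenic dienophiles, to give the racemic adduct F1. Condensation with (S)-1-amino-2-(methoxymethyl)pyrrolidine and chromatographic separation of the two diastereomers give the (10S)-hydrazone F2. Cleavage of F2 with aqueous oxalic acid releases 14.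

Step 10. Conjugate addition of hydroperoxide to the fully substituted, hindered enal may be slow, so that attack at the formyl group (Dakin-type oxidation) or base-induced deconjugation through C7 takes over. The fallback sets out from 14 and returns at 15. NaBH4/CeCl3 reduces the aldehyde to the allylic alcohol F3. VO(acac)2/t-BuOOH then epoxidises the allylic alkene on the face anti to the C10 methyl to give the epoxy alcohol F4. Dess–Martin periodinane oxidises F4 to 15.

Step 17. The two primary hydroxymethyl groups may be discriminated poorly, with silylation of the axial one or of both. The fallback sets out from 18 and returns at 24; it differentiates the groups through an axial C6 alcohol instead.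
- Aqueous HF hydrolyses 18 to the keto diester F5.
- LiAlH4 attacks the ketone from the open face and reduces the esters, giving the tetraol with axial 6-OH F6, in which the axial CH2OH is buried between the syn-axial C10 methyl and 6-OH.
- TBSCl then silylates the exposed equatorial CH2OH to give the silyl ether F7.
- MsCl/Et3N gives the primary mesylate F8.
- Dess–Martin periodinane oxidises the axial 6-OH to give the keto mesylate F9.
- NaI/Zn in DMF at 90 °C reduces the neopentyl mesylate through the iodide F10 to the C19-methyl ketone F11.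
- Li/NH3 reduction of F11 gives 24.

**Further compounds**
F1 | step 9 | racemic Diels–Alder adduct | O=CC1=C(C)CC(O[Si](C(C)C)(C(C)C)C(C)C)=C2C(C(=O)OC)(C(=O)OC)CCCC12C
F2 | step 9 | (E)-hydrazone of 14 with (S)-1-amino-2-(methoxymethyl)pyrrolidine | COC[C@@H]1CCCN1/N=C/C2=C(C)CC(O[Si](C(C)C)(C(C)C)C(C)C)=C3C(C(=O)OC)(C(=O)OC)CCC[C@@]23C
F3 | step 10 | allylic alcohol (CHO of 14 reduced to CH2OH) | OCC1=C(C)CC(O[Si](C(C)C)(C(C)C)C(C)C)=C2C(C(=O)OC)(C(=O)OC)CCC[C@@]12C
F4 | step 10 | 8,9-epoxy alcohol (oxygen anti to C20) | OC[C@]31[C@]2(C)CCCC(C(=O)OC)(C(=O)OC)C2=C(O[Si](C(C)C)(C(C)C)C(C)C)C[C@]1(C)O3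
F5 | step 17 | trans-fused 6-keto 4,4-diester with free 8-OH and 9-vinyl | C=C[C@H]1[C@]2(C)CCCC(C(=O)OC)(C(=O)OC)[C@H]2C(=O)C[C@]1(C)O
F6 | step 17 | tetraol with axial 6-OH (syn to C20) | C=C[C@H]1[C@]2(C)CCCC(CO)(CO)[C@H]2[C@@H](O)C[C@]1(C)O
F7 | step 17 | 18-O-TBS ether with axial 6-OH | C=C[C@H]1[C@]2(C)CCC[C@](CO)(CO[Si](C)(C)C(C)(C)C)[C@H]2[C@@H](O)C[C@]1(C)O
F8 | step 17 | 19-mesylate with axial 6-OH | C=C[C@H]1[C@]2(C)CCC[C@](COS(C)(=O)=O)(CO[Si](C)(C)C(C)(C)C)[C@H]2[C@@H](O)C[C@]1(C)O
F9 | step 17 | 6-keto 19-mesylate | C=C[C@H]1[C@]2(C)CCC[C@](COS(C)(=O)=O)(CO[Si](C)(C)C(C)(C)C)[C@H]2C(=O)C[C@]1(C)O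
F10 | step 17 | 6-keto 19-iodide | C=C[C@H]1[C@]2(C)CCC[C@](CI)(CO[Si](C)(C)C(C)(C)C)[C@H]2C(=O)C[C@]1(C)O
F11 | step 17 | 6-keto C19-methyl compound | C=C[C@H]1[C@]2(C)CCC[C@](C)(CO[Si](C)(C)C(C)(C)C)[C@H]2C(=O)C[C@]1(C)O
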